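## Structural features

The target 20 is a 20-membered macrocyclic bis(bibenzyl) in which four benzene rings are joined in the order A–O–B–CH2CH2–C–O–D–CH2CH2–A by two diaryl ether oxygens and two ethano bridges. Ring A is a phenol whose ether oxygen to ring B lies ortho to the hydroxyl and para to the ethano chain, ring B is 1,3-linked, ring C is 1,4-linked, and ring D is a phenol with its hydroxyl para to the chain and the ring C oxygen ortho to that hydroxyl. The molecule has no stereocentre, so the task is one of connectivity, oxygenation pattern and ring closure only. The two guaiacol-type phenols are prone to oxidation and are carried as methyl ethers to the last step, and the benzylic CH2 groups para to oxygen donors restrict the choice of oxidants. On the way, the fragile functions are the acid-labile, polymerisable 2-aryloxybutadiene and the base- and nucleophile-sensitive terminal ynone. The real difficulty is closing the 20-membered ring in competition with oligomerisation. The key step uses the fact that ring C carries only the ring D oxygen at C1 and the bridge CH2 at C4: it can be assembled from a four-carbon diene on the ring D oxygen and a two-carbon alkyne at the end of the ring B side chain, the bridge CH2 next to ring C passing through the ketone level to polarise the alkyne, so that forming ring C also closes the macrocycle.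

## Logic of the disconnections

20 to 19: the two phenolic O–H groups are traced back to O–CH3. The methyl ethers come with the aromatic building blocks and mask the oxidisable phenols throughout. The forward demand is a demethylation that leaves both diaryl ethers intact.

19 to 18: the CH2 of the B–C bridge that is attached to ring C is traced back to C=O. This carbonyl is what activates and directs the alkyne in the ring-forming step, and it sits exactly where the target needs a benzylic methylene. The forward demand is deoxygenation of an aryl benzyl ketone without touching any ether.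

18 to 17: ring C is taken back from a benzene to a cyclohexa-1,4-diene by adding two hydrogens at its two CH2 positions. The forward step must remove doubly allylic hydrogens while leaving four benzylic CH2 groups alone.

17 to 16: both C–C bonds between the two ring CH2 groups and the two olefinic carbons that come from the alkyne are cut (retro [4+2]). This removes ring C and the macrocycle in one operation and leaves an open chain with only three arenes. The forward step must deliver 1,4 (para) orientation of oxygen and acyl group and must cyclise faster than it oligomerises.

16 to 15 to 14: the ynone is traced to the propargylic alcohol, and this to its O-silyl, C-silyl protected form. The free ynone and the terminal C–H would not survive the boron and titanium steps, so the unmasking is placed last and must avoid acid.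

14 to 13 to 11 and 12: the enol ether C=CH2 is traced to an ester C=O, and the ester O–acyl bond is then cut. The diene thus comes from a phenol in two operations. The forward demand is a methylenation that attacks only the ester carbonyl.

11 to 8 and 9: the aryl–CH2 bond at the ring D end of the D–A bridge is cut. This forms the bridge in its saturated state, so that the alkyne can already be in place, which it could not be if a stilbene had to be hydrogenated. The phenol of 9 becomes the only free hydroxyl of 11, so no two hydroxyls need to be told apart. The forward demand is hydroboration of the vinyl group only.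

8 to 5 and 6: the bond between the carbinol carbon and the alkyne is cut and the silyl ether removed. The forward addition must be faster than enolisation of the aldehyde.

5 to 4 to 3: the aldehyde is traced to the primary alcohol and the vinyl group to an aryl aldehyde. This order ensures that only one aldehyde is present at a time.

3 to 1 and 2: the aryl–O bond on ring A is cut, giving a fluoroarene activated by a para formyl group and a phenol. The forward demand is that the phenoxide reacts and the aliphatic hydroxyl does not.

## Other disconnections considered

Alternative 1: The cut is the central CH2–CH2 bond of the ring D–ring A bridge, traced back to a benzylic C–O bond in the 21-membered dibenzyl ether A1. In the forward direction n-BuLi in THF would deprotonate one OCH2 group and the other benzyl group would shift from oxygen to carbon ([1,2]-Wittig rearrangement), contracting the ring to the racemic 20-membered diarylethanol A2, which would then be deoxygenated and demethylated.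
- In favour: A1 would be closed by a Williamson etherification of a benzylic halide, a macrocyclisation with far more precedent than a macrocyclising cycloaddition; on this point the alternative is the better plan. The contraction itself is unimolecular and needs no dilution, and deprotonation on either side of the oxygen would converge on 19 after deoxygenation.
- Against: the shift goes through a radical pair after C–O homolysis and is usually of moderate efficiency. An ortho-[2,3] shift into the electron-rich benzyl ring, ortho-lithiation next to the methoxy and aryloxy groups, and plain fragmentation would compete.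
- Comparison: structurally the step only moves one bond in a ring whose four arenes and two diaryl ethers must all be made beforehand, whereas the chosen plan creates ring C together with the macrocycle. Mechanistically it is a strongly basic radical-pair process against a neutral pericyclic one. In step economy it is estimated to be several steps longer (second diaryl ether coupling, two benzylic handles, deoxygenation). The plans are equal in that both leave one oxygen function on a bridge carbon for reductive removal and both end with the same demethylation; the stereocentre of A2 is of no consequence.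

Alternative 2: The cut is the O–C(ring D) bond of the ring C–ring D ether. In the forward direction constant-current anodic oxidation (carbon anode, LiClO4, MeOH, high dilution) of the halogenated bisphenol A3 would convert the more easily oxidised ring D dibromophenol into a phenoxonium ion. Its brominated ortho carbon would be captured by the ring C dichlorophenol oxygen to give the macrocyclic bromodienone A4, racemic at the brominated carbon. Zinc reduction would rearomatise ring D, the remaining bromine and both chlorines would be hydrogenolysed, and the ring A methyl ether cleaved.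
- In favour: the diaryl ether would form at room temperature without copper, and the ring D hydroxyl would end up free and ortho to the new ether exactly as in 20, so ring D needs no protecting group. Oxidative phenol coupling of this kind has precedent for closing diaryl ether macrocycles, so on precedent for the ring-closing event the alternative is the better plan.
- Against: four halogens must be introduced as control elements and removed again, and they exclude ordinary catalytic hydrogenation for making the two ethano bridges. The guaiacyl aryl ether of ring A is itself oxidisable at the anode. Methanol or a second molecule can capture the phenoxonium ion, and the choice of which phenol is oxidised rests on a modest difference in oxidation potential.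
- Comparison: structurally it closes at a heteroatom bond with all four arenes prefabricated, against the construction of ring C in the chosen plan. Mechanistically it is a two-electron oxidation through a cation against a thermal cycloaddition; neither needs a metal catalyst in the key step, which is a point of equality. Halogenation, zinc reduction and dehalogenation add at least three steps, so the chosen plan is shorter. The stereocentre of A4 disappears on rearomatisation and is no drawback.

Alternative 3: The cut is the CH2–C(ring A) bond at the ring A end of the D–A bridge, with ring A standing as a cyclohexenone. In the forward direction, under visible light with Ru(bpy)3(PF6)2, Hantzsch ester and i-Pr2NEt, the N-acyloxyphthalimide A5 would accept an electron and lose phthalimide anion and CO2. The primary radical would add to the β-carbon of the 6-aryloxycyclohex-2-enone to give the macrocyclic 3-alkyl-6-aryloxycyclohexanone A6 as a mixture of diastereomers. Dehydrogenation to the phenol and demethylation of ring D would follow.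
- In favour: decarboxylative radical conjugate addition is established chemistry, runs at room temperature and forms an unstrained sp3–sp3 bond. The diastereomer mixture is irrelevant because both centres vanish on aromatisation. In mildness and in precedent for the bond-forming event the alternative is the better plan.
- Against: the α-aryloxy ketone present in A5 and A6 is the kind of unit that reductive photoredox conditions with amine and Hantzsch ester tend to cleave at the C–O bond (ketyl radical anion, loss of aryloxide), which would sever the ring A–ring B ether. At the dilution needed, hydrogen transfer to the primary radical is likely to be faster than closure of a 20-membered ring. The later cyclohexanone-to-phenol oxidation must remove four hydrogens in the presence of four benzylic CH2 groups, a harder aromatisation than the single dehydrogenation of 17.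
- Comparison: both plans make one arene late from a non-aromatic six-membered ring, which is a point of equality. The chosen plan forms two C–C bonds and ring C in its key step, while A6 arises from one bond and ring A must be prefabricated as an enone. The number of steps after the key step is about equal (three in each case).

Key step: step 10

Remark on the chemistry: the hydroxy/silyloxy carbon created in step 4 is racemic in 7, 8, 10, 11 and 13–15 and is erased in step 9; 16 and 17 are isomers (C30H28O5); all five building blocks (1, 2, 6, 9, 12) are taken to be commercial.

## Route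

Step 1
Reactants: 1 4-fluoro-3-methoxybenzaldehyde; 2 3-(2-hydroxyethyl)phenol
Product: 3 4-[3-(2-hydroxyethyl)phenoxy]-3-methoxybenzaldehyde
Conditions: K2CO3, DMF, 110 °C
Reagents that add atoms: none
Why: Nucleophilic aromatic substitution (addition–elimination) at the fluorine-bearing carbon para to the formyl group; K2CO3 forms only the phenoxide of 2, so the aliphatic hydroxyl stays a spectator and the ring A–O–ring B ether is set with the methoxy group ortho to it.

Step 2
Reactants: 3 4-[3-(2-hydroxyethyl)phenoxy]-3-methoxybenzaldehyde
Product: 4 2-[3-(4-ethenyl-2-methoxyphenoxy)phenyl]ethan-1-ol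
Conditions: Ph3PCH3Br, KOt-Bu (excess), THF, 0 °C → rt
Reagents that add atoms: methyltriphenylphosphonium bromide, C[P+](c1ccccc1)(c1ccccc1)c1ccccc1.[Br-]
Why: Wittig methylenation of the aryl aldehyde; the free alcohol is merely deprotonated by the excess base and returns on work-up, and the new vinyl carbon is the future ring D-side CH2 of the D–A bridge.

Step 3
Reactants: 4 2-[3-(4-ethenyl-2-methoxyphenoxy)phenyl]ethan-1-ol
Product: 5 2-[3-(4-ethenyl-2-methoxyphenoxy)phenyl]acetaldehyde
Conditions: Dess–Martin periodinane, CH2Cl2, 0 °C → rt
Reagents that add atoms: none
Why: Dess–Martin oxidation stops at the aldehyde and is fast and near neutral, which limits enolisation and self-condensation of the arylacetaldehyde; the styrene is inert, and 5 is used at once.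

Step 4
Reactants: 5 2-[3-(4-ethenyl-2-methoxyphenoxy)phenyl]acetaldehyde; 6 (triisopropylsilyl)acetylene
Product: 8 tert-butyl({1-[3-(4-ethenyl-2-methoxyphenoxy)phenyl]-4-(triisopropylsilyl)but-3-yn-2-yl}oxy)dimethylsilane (racemic), via lithium propargylic alkoxide 7 (not isolated)
Conditions: 6, n-BuLi, THF, −78 °C; 5; then TBSOTf, 2,6-lutidine, −78 → 0 °C
Reagents that add atoms: tert-butyldimethylsilyl trifluoromethanesulfonate, CC(C)(C)[Si](C)(C)OS(=O)(=O)C(F)(F)F; n-butyllithium, [Li]CCCC (its lithium is in 7 only)
Why: 1,2-Addition of a lithium acetylide to the aldehyde at low temperature, where the weakly basic acetylide adds faster than it enolises, followed by O-silylation of the alkoxide in the same flask; the new stereocentre is formed racemic on purpose because step 9 removes it, and the bulky silyl group shields the alkyne in steps 5 and 7.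

Step 5
Reactants: 8 tert-butyl({1-[3-(4-ethenyl-2-methoxyphenoxy)phenyl]-4-(triisopropylsilyl)but-3-yn-2-yl}oxy)dimethylsilane; 9 5-bromo-2-methoxyphenol
Product: 11 5-{2-[4-(3-{2-[(tert-butyldimethylsilyl)oxy]-4-(triisopropylsilyl)but-3-yn-1-yl}phenoxy)-3-methoxyphenyl]ethyl}-2-methoxyphenol (racemic), via 9-alkyl-9-borabicyclo[3.3.1]nonane 10 (not isolated)
Conditions: 9-BBN, THF, 0 °C → rt; then 9, Pd(OAc)2 (cat.), SPhos, aq. K3PO4, THF, 60 °C
Reagents that add atoms: 9-borabicyclo[3.3.1]nonane, B1C2CCCC1CCC2 (its boron and carbons are in 10 only)
Why: Anti-Markovnikov hydroboration of the terminal vinyl group and B-alkyl Suzuki–Miyaura coupling with the aryl bromide form the ring D–CH2CH2–ring A bridge directly in saturated form, so no hydrogenation is needed and the alkyne can stay; the silylalkyne flanked by a branched carbon is far too hindered for 9-BBN under these conditions, and 9 is added only after the B–H reagent is consumed so that its phenol reacts as a harmless phenoxide.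

Step 6
Reactants: 11 5-{2-[4-(3-{2-[(tert-butyldimethylsilyl)oxy]-4-(triisopropylsilyl)but-3-yn-1-yl}phenoxy)-3-methoxyphenyl]ethyl}-2-methoxyphenol; 12 acryloyl chloride
Product: 13 5-{2-[4-(3-{2-[(tert-butyldimethylsilyl)oxy]-4-(triisopropylsilyl)but-3-yn-1-yl}phenoxy)-3-methoxyphenyl]ethyl}-2-methoxyphenyl prop-2-enoate (racemic)
Conditions: 12, Et3N, CH2Cl2, 0 °C
Reagents that add atoms: none
Why: O-Acylation of the only free hydroxyl with an acid chloride and amine base; low temperature keeps conjugate addition and polymerisation of the acrylate in check.

Step 7
Reactants: 13 5-{2-[4-(3-{2-[(tert-butyldimethylsilyl)oxy]-4-(triisopropylsilyl)but-3-yn-1-yl}phenoxy)-3-methoxyphenyl]ethyl}-2-methoxyphenyl prop-2-enoate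
Product: 14 2-(buta-1,3-dien-2-yloxy)-4-{2-[4-(3-{2-[(tert-butyldimethylsilyl)oxy]-4-(triisopropylsilyl)but-3-yn-1-yl}phenoxy)-3-methoxyphenyl]ethyl}-1-methoxybenzene (racemic)
Conditions: Cp2Ti(μ-CH2)(μ-Cl)AlMe2 (Tebbe reagent), pyridine (cat.), THF–toluene, −40 → 0 °C; cold aq. NaOH; basic alumina
Reagents that add atoms: Tebbe reagent, Cp2Ti(μ-CH2)(μ-Cl)AlMe2, C[Al-]1(C)C[Ti]([Cl+]1)(C1C=CC=C1)C1C=CC=C1
Why: Tebbe methylenation of the ester carbonyl through an oxatitanacyclobutane turns the aryl acrylate into the 2-aryloxybuta-1,3-diene, a transformation known for aryl esters and for α,β-unsaturated esters; the oxophilic titanium methylidene takes the carbonyl at low temperature well before it can engage the hindered silylalkyne, and the basic work-up protects the acid-labile enol ether.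

Step 8
Reactants: 14 2-(buta-1,3-dien-2-yloxy)-4-{2-[4-(3-{2-[(tert-butyldimethylsilyl)oxy]-4-(triisopropylsilyl)but-3-yn-1-yl}phenoxy)-3-methoxyphenyl]ethyl}-1-methoxybenzene
Product: 15 1-[3-(4-{2-[3-(buta-1,3-dien-2-yloxy)-4-methoxyphenyl]ethyl}-2-methoxyphenoxy)phenyl]but-3-yn-2-ol (racemic)
Conditions: TBAF, THF, 0 °C → rt
Reagents that add atoms: none
Why: Fluoride cleaves both the O–Si bond and the Si–C(sp) bond in one operation; the medium is basic, which the enol ether diene tolerates.

Step 9
Reactants: 15 1-[3-(4-{2-[3-(buta-1,3-dien-2-yloxy)-4-methoxyphenyl]ethyl}-2-methoxyphenoxy)phenyl]but-3-yn-2-ol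
Product: 16 1-[3-(4-{2-[3-(buta-1,3-dien-2-yloxy)-4-methoxyphenyl]ethyl}-2-methoxyphenoxy)phenyl]but-3-yn-2-one (seco aryloxydiene ynone)
Conditions: MnO2 (activated, excess), BHT (trace), CH2Cl2, rt; filtration, used at once
Reagents that add atoms: none
Why: MnO2 oxidises propargylic alcohols to ynones under neutral heterogeneous conditions that leave the enol ether diene and the benzylic positions alone; the racemic carbinol centre disappears here, and 16 is not stored because terminal ynones polymerise and add nucleophiles readily.

Step 10
Reactants: 16 1-[3-(4-{2-[3-(buta-1,3-dien-2-yloxy)-4-methoxyphenyl]ethyl}-2-methoxyphenoxy)phenyl]but-3-yn-2-one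
Product: 17 macrocyclic 1-acyl-4-aryloxycyclohexa-1,4-diene (the 20-membered di-O-methyl macrocycle in which ring C is a cyclohexa-1,4-diene bearing the ring D oxygen on C4 and the C(=O)CH2 link to ring B on C1)
Conditions: toluene (degassed, about 0.5 mM final), BHT (cat.), 110 °C, syringe-pump addition of 16
Reagents that add atoms: none
Why: Proposed new method: a concerted but asynchronous [4+2] cycloaddition of normal electron demand is expected between the electron-rich 2-aryloxydiene (HOMO raised by the oxygen lone pair) and the electron-poor terminal ynone (LUMO lowered by the carbonyl), in which the diene terminus attached to the oxygen-bearing carbon bonds first to the ynone β-carbon, so that ether oxygen and acyl carbon end up 1,4 on the new ring. The closest known reaction type is the intermolecular para-selective Diels–Alder reaction of 2-oxygenated butadienes with alkynyl ketones, together with type 2 intramolecular Diels–Alder reactions and arene-forming cycloadditions used for macrocyclisation; new here is that a 16-atom tether joins C2 of the diene to the acyl carbon. Ring C is closed by the cycloaddition itself, both new C–C bonds forming in the pericyclic event, and the 20-membered ring is closed in the same event because the tether then spans the 1 and 4 positions of ring C, a para-bridged closure and not an end-to-end ring closure of its own. No stereocentre is created, since both new sp3 carbons are CH2 groups. The step needs para and not meta regiochemistry, which is secured by the matched polarisation of the partners (largest HOMO coefficient at C1 of the diene, largest LUMO coefficient at the ynone β-carbon) and is not opposed by the long flexible tether, which can reach either orientation. It also needs ring closure to outrun intermolecular cycloaddition and ynone polymerisation, which is addressed by slow addition into hot toluene at sub-millimolar concentration with a radical inhibitor. The activating carbonyl sits exactly where the target has a benzylic CH2 and is erased in step 12. The temperature is held near 110 °C because both the aryl dienyl ether and the ynone have limited thermal stability.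

Step 11
Reactants: 17 macrocyclic 1-acyl-4-aryloxycyclohexa-1,4-diene
Product: 18 macrocyclic aryl benzyl ketone (the 20-membered di-O-methyl macrocycle with aromatic ring C and C=O on the bridge carbon attached to ring C)
Conditions: DDQ (1.1 equiv), toluene, 0 °C → rt, on the concentrated crude solution of 17
Reagents that add atoms: none
Why: DDQ dehydrogenation by hydride abstraction from a doubly allylic CH2 and proton loss, driven by aromatisation of ring C; one equivalent at low temperature keeps the oxidant away from the benzylic CH2 groups para to oxygen donors.

Step 12
Reactants: 18 macrocyclic aryl benzyl ketone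
Product: 19 di-O-methyl ether of the target (20-membered macrocycle with both bridges as CH2CH2)
Conditions: Et3SiH (excess), CF3CO2H, CH2Cl2, 0 °C → rt
Reagents that add atoms: none
Why: Ionic hydrogenation: the protonated aryl ketone takes hydride from the silane, the benzylic alcohol ionises to a cation stabilised by the para aryloxy group, and a second hydride gives the methylene; a hydride shift to the neighbouring carbon or loss of a proton to a stilbene would both be reduced to the same product, and aryl ethers are inert.

Step 13
Reactants: 19 di-O-methyl ether of the target
Product: 20 target macrocyclic bis(bibenzyl) diphenol (CNP0329842.0)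
Conditions: BBr3, CH2Cl2, −78 °C → rt; H2O
Reagents that add atoms: none
Why: Lewis acid demethylation: boron binds the methoxy oxygen and bromide attacks the methyl carbon by SN2; the diaryl ethers offer no sp3 carbon for this attack and survive.

## Compound list

1 | 4-fluoro-3-methoxybenzaldehyde | COc1cc(C=O)ccc1F | starting material
2 | 3-(2-hydroxyethyl)phenol | OCCc1cccc(O)c1 | starting material
3 | 4-[3-(2-hydroxyethyl)phenoxy]-3-methoxybenzaldehyde | COc1cc(C=O)ccc1Oc1cccc(CCO)c1 | intermediate
4 | 2-[3-(4-ethenyl-2-methoxyphenoxy)phenyl]ethan-1-ol | COc1cc(C=C)ccc1Oc1cccc(CCO)c1 | intermediate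
5 | 2-[3-(4-ethenyl-2-methoxyphenoxy)phenyl]acetaldehyde | COc1cc(C=C)ccc1Oc1cccc(CC=O)c1 | intermediate
6 | (triisopropylsilyl)acetylene | C#C[Si](C(C)C)(C(C)C)C(C)C | starting material
7 | lithium 1-[3-(4-ethenyl-2-methoxyphenoxy)phenyl]-4-(triisopropylsilyl)but-3-yn-2-olate (racemic, not isolated) | [Li+].[O-]C(Cc1cccc(Oc2ccc(C=C)cc2OC)c1)C#C[Si](C(C)C)(C(C)C)C(C)C | intermediate
8 | tert-butyl({1-[3-(4-ethenyl-2-methoxyphenoxy)phenyl]-4-(triisopropylsilyl)but-3-yn-2-yl}oxy)dimethylsilane (racemic) | C=Cc1ccc(Oc2cccc(CC(O[Si](C)(C)C(C)(C)C)C#C[Si](C(C)C)(C(C)C)C(C)C)c2)c(OC)c1 | intermediate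
9 | 5-bromo-2-methoxyphenol | COc1ccc(Br)cc1O | starting material
10 | 9-{2-[4-(3-{2-[(tert-butyldimethylsilyl)oxy]-4-(triisopropylsilyl)but-3-yn-1-yl}phenoxy)-3-methoxyphenyl]ethyl}-9-borabicyclo[3.3.1]nonane (racemic, not isolated) | COc1cc(CCB2C3CCCC2CCC3)ccc1Oc1cccc(CC(O[Si](C)(C)C(C)(C)C)C#C[Si](C(C)C)(C(C)C)C(C)C)c1 | intermediate
11 | 5-{2-[4-(3-{2-[(tert-butyldimethylsilyl)oxy]-4-(triisopropylsilyl)but-3-yn-1-yl}phenoxy)-3-methoxyphenyl]ethyl}-2-methoxyphenol (racemic) | COc1ccc(CCc2ccc(Oc3cccc(CC(O[Si](C)(C)C(C)(C)C)C#C[Si](C(C)C)(C(C)C)C(C)C)c3)c(OC)c2)cc1O | intermediate
12 | acryloyl chloride | C=CC(Cl)=O | starting material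
13 | 5-{2-[4-(3-{2-[(tert-butyldimethylsilyl)oxy]-4-(triisopropylsilyl)but-3-yn-1-yl}phenoxy)-3-methoxyphenyl]ethyl}-2-methoxyphenyl prop-2-enoate (racemic) | C=CC(=O)Oc1cc(CCc2ccc(Oc3cccc(CC(O[Si](C)(C)C(C)(C)C)C#C[Si](C(C)C)(C(C)C)C(C)C)c3)c(OC)c2)ccc1OC | intermediate
14 | 2-(buta-1,3-dien-2-yloxy)-4-{2-[4-(3-{2-[(tert-butyldimethylsilyl)oxy]-4-(triisopropylsilyl)but-3-yn-1-yl}phenoxy)-3-methoxyphenyl]ethyl}-1-methoxybenzene (racemic) | C=CC(=C)Oc1cc(CCc2ccc(Oc3cccc(CC(O[Si](C)(C)C(C)(C)C)C#C[Si](C(C)C)(C(C)C)C(C)C)c3)c(OC)c2)ccc1OC | intermediate
15 | 1-[3-(4-{2-[3-(buta-1,3-dien-2-yloxy)-4-methoxyphenyl]ethyl}-2-methoxyphenoxy)phenyl]but-3-yn-2-ol (racemic) | C=CC(=C)Oc1cc(CCc2ccc(Oc3cccc(CC(O)C#C)c3)c(OC)c2)ccc1OC | intermediate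
16 | 1-[3-(4-{2-[3-(buta-1,3-dien-2-yloxy)-4-methoxyphenyl]ethyl}-2-methoxyphenoxy)phenyl]but-3-yn-2-one (seco aryloxydiene ynone) | C=CC(=C)Oc1cc(CCc2ccc(Oc3cccc(CC(=O)C#C)c3)c(OC)c2)ccc1OC | intermediate
17 | macrocyclic 1-acyl-4-aryloxycyclohexa-1,4-diene (20-membered, di-O-methyl) | COc1cc2ccc1Oc1cccc(c1)CC(=O)C1=CCC(=CC1)Oc1cc(ccc1OC)CC2 | intermediate
18 | macrocyclic aryl benzyl ketone (ring C aromatic, di-O-methyl) | COc1cc2ccc1Oc1cccc(c1)CC(=O)c1ccc(cc1)Oc1cc(ccc1OC)CC2 | intermediate
19 | di-O-methyl ether of the target | COc1cc2ccc1Oc1cccc(c1)CCc1ccc(cc1)Oc1cc(ccc1OC)CC2 | intermediate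
20 | target macrocyclic bis(bibenzyl) diphenol (CNP0329842.0) | Oc1cc2ccc1Oc1cccc(c1)CCc1ccc(cc1)Oc1cc(ccc1O)CC2 | target

## Step count and least certain steps

Total: 13 steps. Longest linear sequence: 13 steps (from 1 and 2 to 20); 6, 9 and 12 enter as purchased building blocks. Nine steps lead to the precursor 16, and three follow the key step.

**Step 10 (key step).** What may go wrong: ring closure to a 20-membered ring has a low effective molarity, so intermolecular cycloaddition, ynone polymerisation or thermal decay of the enol ether may consume 16 before it cyclises. Raising the temperature to compensate would open further decay channels of the aryl dienyl ether.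

Fallback with known reactions only, setting out from 8 (with 9 and 12) and returning at 18: the ring C-forming cycloaddition is run between two molecules and the macrocycle is closed afterwards at the D–A bridge. TBAF converts 8 into 1-[3-(4-ethenyl-2-methoxyphenoxy)phenyl]but-3-yn-2-ol F1, and MnO2 gives 1-[3-(4-ethenyl-2-methoxyphenoxy)phenyl]but-3-yn-2-one F2. In parallel 9 is acylated with 12 to 5-bromo-2-methoxyphenyl prop-2-enoate F3 and methylenated with the Tebbe reagent to 4-bromo-2-(buta-1,3-dien-2-yloxy)-1-methoxybenzene F4, a small and alkyne-free diene. Heating F2 with an excess of F4 in concentrated toluene solution should give, by the known para-selective intermolecular Diels–Alder reaction, 1-[4-(5-bromo-2-methoxyphenoxy)cyclohexa-1,4-dien-1-yl]-2-[3-(4-ethenyl-2-methoxyphenoxy)phenyl]ethan-1-one F5. DDQ then aromatises it to 1-[4-(5-bromo-2-methoxyphenoxy)phenyl]-2-[3-(4-ethenyl-2-methoxyphenoxy)phenyl]ethan-1-one F6. A Heck cyclisation at high dilution (Pd(OAc)2, P(o-tol)3, Et3N, DMF, 100 °C) joins the aryl bromide to the styrene terminus to give the macrocyclic (E)-stilbene ketone F7. Hydrogenation (H2, Pd/C, EtOAc) saturates the stilbene and delivers 18.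

**Step 7.** What may go wrong: the titanium methylidene may engage the silylalkyne instead of the ester carbonyl, or the aluminium Lewis acid set free may polymerise or hydrolyse the new diene during work-up.

Fallback without titanium, setting out from 11 and returning at 14: palladium-catalysed allylic etherification of 11 with 2-vinyloxirane (Pd2(dba)3, racemic trans-1,2-diaminocyclohexane bis(2-diphenylphosphinobenzamide) ligand, CH2Cl2), in which the alkoxide of the opened epoxide steers the phenol to the internal allyl terminus, should give the branched 2-aryloxybut-3-en-1-ol F8. Conversion with I2, PPh3 and imidazole gives the 2-aryloxy-1-iodobut-3-ene F9. E2 elimination with KOt-Bu in THF at 0 °C removes the only β-hydrogen, which is allylic and next to oxygen, and gives 14.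

**Step 5.** What may go wrong: slow oxidative addition into the electron-rich bromophenolate may let the alkylborane decay by protodeboronation, or some hydroboration of the alkyne may occur if excess borane is present.

Fallback without a boron reagent, setting out from 8 and 9 and returning at 11: a Heck coupling (Pd(OAc)2, P(o-tol)3, Et3N, DMF, 100 °C) gives the (E)-stilbene phenol F10. Its C=C bond is then saturated with diimide (p-toluenesulfonylhydrazide, NaOAc, aqueous DME, reflux), a non-catalytic reduction used for stilbenes when other reducible groups must be spared and for which the shielded silylalkyne should be too hindered. This gives 11.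

**Step 12.** What may go wrong: the reduction may stall at the benzylic alcohol or its trifluoroacetate, or the benzylic cation may alkylate an electron-rich ring across the macrocycle before the silane reaches it.

Fallback through an anionic instead of a cationic pathway, setting out from 18 and returning at 19: Wolff–Kishner reduction (N2H4·H2O, KOH, diethylene glycol, 120 → 195 °C) through the macrocyclic hydrazone F11. Any partial loss of a methyl group under these conditions would be harmless because step 13 removes both.

## Further compounds

F1 | step 10 | 1-[3-(4-ethenyl-2-methoxyphenoxy)phenyl]but-3-yn-2-ol (racemic) | COc1cc(C=C)ccc1Oc1cccc(CC(O)C#C)c1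
F2 | step 10 | 1-[3-(4-ethenyl-2-methoxyphenoxy)phenyl]but-3-yn-2-one | COc1cc(C=C)ccc1Oc1cccc(CC(=O)C#C)c1
F3 | step 10 | 5-bromo-2-methoxyphenyl prop-2-enoate | C=CC(=O)Oc1cc(Br)ccc1OC
F4 | step 10 | 4-bromo-2-(buta-1,3-dien-2-yloxy)-1-methoxybenzene | C=CC(=C)Oc1cc(Br)ccc1OC
F5 | step 10 | 1-[4-(5-bromo-2-methoxyphenoxy)cyclohexa-1,4-dien-1-yl]-2-[3-(4-ethenyl-2-methoxyphenoxy)phenyl]ethan-1-one | COc1cc(C=C)ccc1Oc1cccc(CC(=O)C2=CCC(Oc3cc(Br)ccc3OC)=CC2)c1
F6 | step 10 | 1-[4-(5-bromo-2-methoxyphenoxy)phenyl]-2-[3-(4-ethenyl-2-methoxyphenoxy)phenyl]ethan-1-one | COc1cc(C=C)ccc1Oc1cccc(CC(=O)c2ccc(Oc3cc(Br)ccc3OC)cc2)c1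
F7 | step 10 | macrocyclic (E)-stilbene ketone (18 with an E double bond in the D–A bridge) | O=C1Cc2cccc(c2)Oc2ccc(cc2OC)/C=C/c2ccc(OC)c(c2)Oc2ccc1cc2
F8 | step 7 | 2-(5-{2-[4-(3-{2-[(tert-butyldimethylsilyl)oxy]-4-(triisopropylsilyl)but-3-yn-1-yl}phenoxy)-3-methoxyphenyl]ethyl}-2-methoxyphenoxy)but-3-en-1-ol (mixture of diastereomers) | OCC(C=C)Oc1cc(CCc2ccc(Oc3cccc(CC(O[Si](C)(C)C(C)(C)C)C#C[Si](C(C)C)(C(C)C)C(C)C)c3)c(OC)c2)ccc1OC
F9 | step 7 | 4-{2-[4-(3-{2-[(tert-butyldimethylsilyl)oxy]-4-(triisopropylsilyl)but-3-yn-1-yl}phenoxy)-3-methoxyphenyl]ethyl}-2-[(1-iodobut-3-en-2-yl)oxy]-1-methoxybenzene (mixture of diastereomers) | ICC(C=C)Oc1cc(CCc2ccc(Oc3cccc(CC(O[Si](C)(C)C(C)(C)C)C#C[Si](C(C)C)(C(C)C)C(C)C)c3)c(OC)c2)ccc1OC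
F10 | step 5 | 5-{(E)-2-[4-(3-{2-[(tert-butyldimethylsilyl)oxy]-4-(triisopropylsilyl)but-3-yn-1-yl}phenoxy)-3-methoxyphenyl]ethenyl}-2-methoxyphenol (racemic) | COc1ccc(/C=C/c2ccc(Oc3cccc(CC(O[Si](C)(C)C(C)(C)C)C#C[Si](C(C)C)(C(C)C)C(C)C)c3)c(OC)c2)cc1O
F11 | step 12 | hydrazone of the macrocyclic aryl benzyl ketone 18 | COc1cc2ccc1Oc1cccc(c1)CC(=NN)c1ccc(cc1)Oc1cc(ccc1OC)CC2
A1 | alternative 1 | 21-membered macrocyclic dibenzyl ether (di-O-methyl) | COc1cc2ccc1Oc1cccc(c1)CCc1ccc(cc1)Oc1cc(ccc1OC)COC2
A2 | alternative 1 | macrocyclic 1,2-diarylethanol (racemic, di-O-methyl) | COc1cc2ccc1Oc1cccc(c1)CCc1ccc(cc1)Oc1cc(ccc1OC)CC2O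
A3 | alternative 2 | 2,6-dibromo-4-{2-[4-(3-{2-(3,5-dichloro-4-hydroxyphenyl)ethyl}phenoxy)-3-methoxyphenyl]ethyl}phenol | Oc1c(Br)cc(CCc2ccc(Oc3cccc(CCc4cc(Cl)c(O)c(Cl)c4)c3)c(OC)c2)cc1Br
A4 | alternative 2 | macrocyclic 6-aryloxy-2,6-dibromocyclohexa-2,4-dienone (racemic at the brominated sp3 carbon) | O=C1C(Br)=CC2=CC1(Br)Oc1c(Cl)cc(cc1Cl)CCc1cccc(c1)Oc1ccc(cc1OC)CC2
A5 | alternative 3 | 1,3-dioxoisoindolin-2-yl 3-{4-methoxy-3-[4-(2-{3-[(2-oxocyclohex-3-en-1-yl)oxy]phenyl}ethyl)phenoxy]phenyl}propanoate (racemic) | COc1ccc(CCC(=O)ON2C(=O)c3ccccc3C2=O)cc1Oc1ccc(CCc2cccc(OC3CCC=CC3=O)c2)cc1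
A6 | alternative 3 | macrocyclic 3-alkyl-6-aryloxycyclohexanone (mixture of diastereomers) | COc1ccc2cc1Oc1ccc(cc1)CCc1cccc(c1)OC1CCC(CC2)CC1=O
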